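**Strategy.** Ring A (the butenolide O1–C2–C3–C4–C5) is closed last, so the synthesis rests on a stereodefined acyclic C3=C4 alkene that carries C2 and C5 on the same side. The key step exploits the C1' hydroxyl on the carbon attached to C3. As a magnesium alkoxide it directs a copper-catalysed anti addition of a masked hydroxymethyl carbon (future C2) and magnesium across a C3≡C4 triple bond. Bromination of the C4–Mg bond then delivers the C4 bromide. One operation thus forms C2–C3 and C4–Br and fixes the alkene geometry. Its substrate is an enantioenriched (R)-diynol whose distal alkyne (future C5–C6) is capped with Me3Si.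

Key step: step 4

Remark: the SMILES is read as the (1'R) acetate with an (E)-bromomethylene group, i.e. the bromine on exocyclic C6 lies on the side of C4 and anti to O1. Numbering used: O1, C2 (carbonyl), C3, C4 (Br), C5, C6 (=CHBr), C1' (carbinol).

**Step 1**
Reactants: 1 1,4-bis(trimethylsilyl)buta-1,3-diyne; 2 butanoyl chloride
Product: 3 1-(trimethylsilyl)octa-1,3-diyn-5-one
Conditions: AlCl3 (1.05 equiv), CH2Cl2, −20 → 0 °C
Reagents that add atoms: none
Why: Friedel–Crafts-type ipso acyl-desilylation of an alkynylsilane, in which the acylium–AlCl3 complex attacks the silyl-bearing alkyne carbon, Me3SiCl leaves, and the electron-poor ynone formed is too deactivated for a second acylation at the remaining silyl terminus.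

**Step 2**
Reactants: 3 1-(trimethylsilyl)octa-1,3-diyn-5-one
Product: 4 (5R)-1-(trimethylsilyl)octa-1,3-diyn-5-ol
Conditions: Ru[(R,R)-TsNCH(Ph)CH(Ph)NH](p-cymene) (2 mol%, preformed from RuCl[(R,R)-TsDPEN](p-cymene) and KOH), i-PrOH, rt
Reagents that add atoms: none
Why: Noyori asymmetric transfer hydrogenation of an alkynyl ketone, in which the bifunctional Ru–H/N–H catalyst differentiates the linear diynyl π-substituent from the propyl chain; the (R,R)-ligand should give the (R)-carbinol by analogy with alkynyl methyl ketones, where the (S,S)-catalyst gives (S)-alcohols, and the base-free catalyst spares the C–Si bond.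

**Step 3**
Reactants: 5 (chloromethyl)isopropoxydimethylsilane
Product: 6 [(isopropoxydimethylsilyl)methyl]magnesium chloride
Conditions: Mg turnings, THF, reflux (trace BrCH2CH2Br to initiate)
Reagents that add atoms: magnesium, [Mg]
Why: Grignard formation by magnesium insertion into the C–Cl bond of an α-silyl chloride, giving the standard nucleophilic hydroxymethyl equivalent whose Si–O-i-Pr group is stable to the reagent.

**Step 4**
Reactants: 4 (5R)-1-(trimethylsilyl)octa-1,3-diyn-5-ol; 6 [(isopropoxydimethylsilyl)methyl]magnesium chloride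
Product: 9 (3E,5R)-3-bromo-4-[(isopropoxydimethylsilyl)methyl]-1-(trimethylsilyl)oct-3-en-1-yn-5-ol, via chloromagnesium alkoxide 7 (not isolated), via oxamagnesacycle 8 (not isolated)
Conditions: 6 (2.5 equiv), CuI (10 mol%), Et2O/THF, 0 °C → rt; then NBS (1.7 equiv) in THF, −78 → 0 °C; aq. NH4Cl/Na2S2O3
Reagents that add atoms: N-bromosuccinimide, O=C1CCC(=O)N1Br
Why: One equivalent of 6 deprotonates the carbinol to alkoxide 7; a silylmethylcopper species formed from CuI and 6 then transfers CH2Si to C3 while the alkoxide-bound magnesium takes C4 from the opposite face, giving the five-membered oxamagnesacycle 8 (O, C1', C3, C4, Mg), and NBS replaces the C4–Mg bond by C4–Br with retention. The closest known reaction type is the CuI-catalysed anti-carbomagnesiation of propargylic alcohols with alkyl and silylmethyl Grignard reagents, followed by halogen quench of the chelated alkenylmagnesium. No ring of the target is closed; the only ring is the transient magnesacycle, which closes in an endo sense across C3≡C4 and is opened again by NBS and work-up. No stereocentre is created and C1' is not touched; the one new stereo element, the C3=C4 geometry, is dictated by the chelate, which holds magnesium (later Br) cis to C1' and so places the new carbon (future C2) cis to the alkynyl arm (future C5–C6). The step needs proximal regiochemistry (carbon to C3 and not to the distal alkyne), anti addition and bromination at C4 only. Alkoxide chelation, stabilisation of the C4–Mg bond by the neighbouring alkyne, and the Me3Si cap (no acidic alkyne C–H, steric shielding of the distal triple bond) should secure these.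

**Step 5**
Reactants: 9 (3E,5R)-3-bromo-4-[(isopropoxydimethylsilyl)methyl]-1-(trimethylsilyl)oct-3-en-1-yn-5-ol
Product: 10 (2Z,3R)-2-(1-bromoprop-2-yn-1-ylidene)hexane-1,3-diol
Conditions: KF, KHCO3, 30% H2O2, THF/MeOH (1:1), rt
Reagents that add atoms: hydrogen peroxide, OO
Why: Tamao oxidation, in which fluoride-assisted peroxide attack at the alkoxysilane is followed by 1,2-shift of the allylic CH2 from Si to O without touching the C3=C4 geometry, while KF/KHCO3 in methanol removes the alkynyl Me3Si group in the same flask.

**Step 6**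
Reactants: 10 (2Z,3R)-2-(1-bromoprop-2-yn-1-ylidene)hexane-1,3-diol
Product: 12 (2E)-3-bromo-2-[(1R)-1-hydroxybutyl]pent-2-en-4-ynoic acid, via hydroxy enal 11 (not isolated)
Conditions: TEMPO (20 mol%), PhI(OAc)2 (1.1 equiv), CH2Cl2, rt; then t-BuOH/H2O, 2-methylbut-2-ene, NaH2PO4, NaClO2, 0 °C → rt
Reagents that add atoms: sodium chlorite (NaClO2), [Na+].[O-]Cl=O
Why: Oxoammonium (TEMPO/PhI(OAc)2) oxidation is selective for the unhindered primary allylic alcohol over the secondary C1' carbinol and stops at enal 11, which the Pinnick chlorite oxidation converts to the C2 acid without affecting the alkene geometry, the alkyne or the C1' stereocentre.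

**Step 7**
Reactants: 12 (2E)-3-bromo-2-[(1R)-1-hydroxybutyl]pent-2-en-4-ynoic acid
Product: 14 (2E)-2-[(1R)-1-acetoxybutyl]-3-bromopent-2-en-4-ynoic acid, via mixed anhydride 13 (not isolated)
Conditions: Ac2O (3 equiv), pyridine, DMAP (5 mol%), CH2Cl2, 0 °C; then H2O/THF, rt; dilute HCl work-up
Reagents that add atoms: acetic anhydride, CC(=O)OC(C)=O
Why: DMAP-catalysed O-acylation of the secondary alcohol with retention at C1'; the carboxyl group is acylated as well to mixed anhydride 13, which water cleaves at the less hindered acetyl carbonyl in the hydrolytic stage, returning the free acid.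

**Step 8**
Reactants: 14 (2E)-2-[(1R)-1-acetoxybutyl]-3-bromopent-2-en-4-ynoic acid
Product: 15 (1R)-1-[(5E)-4-bromo-5-(bromomethylidene)-2-oxo-2,5-dihydrofuran-3-yl]butyl acetate (acetoxyfimbrolide)
Conditions: NBS (1.1 equiv), KHCO3 (1.1 equiv), Bu4NOH (cat.), CH2Cl2/H2O, 0 °C → rt, dark
Reagents that add atoms: N-bromosuccinimide, O=C1CCC(=O)N1Br
Why: Bromolactonisation of an alkynoic acid, in which the terminal alkyne is activated by electrophilic bromine and the cis-disposed carboxylate attacks the internal carbon C5 from the opposite face (5-exo-dig, Markovnikov), closing ring A and placing Br on C6 anti to O1, which is the (E)-bromomethylene geometry of the target.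

**Compound list**
1 | 1,4-bis(trimethylsilyl)buta-1,3-diyne | C[Si](C)(C)C#CC#C[Si](C)(C)C | starting material
2 | butanoyl chloride | CCCC(Cl)=O | starting material
3 | 1-(trimethylsilyl)octa-1,3-diyn-5-one | CCCC(=O)C#CC#C[Si](C)(C)C | intermediate
4 | (5R)-1-(trimethylsilyl)octa-1,3-diyn-5-ol | CCC[C@@H](O)C#CC#C[Si](C)(C)C | intermediate
5 | (chloromethyl)isopropoxydimethylsilane | CC(C)O[Si](C)(C)CCl | starting material
6 | [(isopropoxydimethylsilyl)methyl]magnesium chloride | CC(C)O[Si](C)(C)C[Mg]Cl | intermediate
7 | chloromagnesium (5R)-1-(trimethylsilyl)octa-1,3-diyn-5-olate | CCC[C@@H](O[Mg]Cl)C#CC#C[Si](C)(C)C | intermediate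
8 | (5R)-4-[(isopropoxydimethylsilyl)methyl]-5-propyl-3-[(trimethylsilyl)ethynyl]-2,5-dihydro-1,2-oxamagnesole | CCC[C@@H]1C(C[Si](C)(C)OC(C)C)=C(C#C[Si](C)(C)C)[Mg]O1 | intermediate
9 | (3E,5R)-3-bromo-4-[(isopropoxydimethylsilyl)methyl]-1-(trimethylsilyl)oct-3-en-1-yn-5-ol (silylmethyl cis to the alkyne, Br cis to the carbinol carbon) | CCC[C@@H](O)/C(C[Si](C)(C)OC(C)C)=C(\Br)C#C[Si](C)(C)C | intermediate
10 | (2Z,3R)-2-(1-bromoprop-2-yn-1-ylidene)hexane-1,3-diol | CCC[C@@H](O)/C(CO)=C(\Br)C#C | intermediate
11 | (2E)-3-bromo-2-[(1R)-1-hydroxybutyl]pent-2-en-4-ynal | CCC[C@@H](O)/C(C=O)=C(\Br)C#C | intermediate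
12 | (2E)-3-bromo-2-[(1R)-1-hydroxybutyl]pent-2-en-4-ynoic acid | CCC[C@@H](O)/C(C(=O)O)=C(\Br)C#C | intermediate
13 | acetic (2E)-2-[(1R)-1-acetoxybutyl]-3-bromopent-2-en-4-ynoic anhydride | CCC[C@@H](OC(C)=O)/C(C(=O)OC(C)=O)=C(\Br)C#C | intermediate
14 | (2E)-2-[(1R)-1-acetoxybutyl]-3-bromopent-2-en-4-ynoic acid | CCC[C@@H](OC(C)=O)/C(C(=O)O)=C(\Br)C#C | intermediate
15 | (1R)-1-[(5E)-4-bromo-5-(bromomethylidene)-2-oxo-2,5-dihydrofuran-3-yl]butyl acetate (acetoxyfimbrolide) | CCC[C@@H](OC(C)=O)C1=C(Br)/C(=C\Br)OC1=O | target

**Step count.** Total: 8 steps. Longest linear sequence: 7 steps (1, 2, 4, 5, 6, 7, 8 from compound 1); step 3 prepares the Grignard reagent on a side branch.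

**Steps most likely to fail**

Step 4. The transfer of the α-silyl alkyl group from copper/magnesium to C3 may be slow, and unselective addition to the distal alkyne may then compete. The C4–Mg bond may also leak into its butatrienyl form, eroding the geometry or brominating at the far terminus, and excess NBS may bromodesilylate the allylic C–Si bond. Exchange of the isopropoxy group on silicon by the C1' alkoxide would be harmless, since the Si–O bond needed for oxidation remains. The fallback changes the C2 synthon and the way it is unveiled. It sets out from 4: uncatalysed anti-carbomagnesiation with vinylmagnesium chloride (THF/toluene, heat), a well-established variant of this addition, followed by the same NBS quench should give (3Z,5R)-3-bromo-4-ethenyl-1-(trimethylsilyl)oct-3-en-1-yn-5-ol F1. K2CO3 in MeOH removes the alkynyl silyl group to give (3Z,5R)-3-bromo-4-ethenyloct-3-en-1-yn-5-ol F2. Lemieux–Johnson cleavage (OsO4 cat., NaIO4, 2,6-lutidine, dioxane/H2O) of the only monosubstituted, electron-richer alkene then gives the hydroxy enal. The route is rejoined at 11, which is carried through the chlorite stage of step 6; the Tamao step is no longer needed.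

Step 8. Ring closure may go partly 6-endo to a pyranone, bromine transfer may lose its anti stereospecificity, and light or nucleophiles may isomerise the kinetically formed (E)-bromomethylene group to the less crowded isomer. The fallback separates ring closure from bromine introduction. It sets out from 14: Hg(OAc)2 in CH2Cl2 closes the lactone by anti oxymercuration (5-exo-dig), and exchange with aqueous NaCl gives (1R)-1-[(5E)-4-bromo-5-[(chloromercurio)methylidene]-2-oxo-2,5-dihydrofuran-3-yl]butyl acetate F3. Bromodemercuration with NBS in MeCN at 0 °C in the dark proceeds with retention and comes back at 15.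

Step 6. Discrimination between the primary and the secondary allylic hydroxyl may be incomplete (over-oxidation at C1' would destroy the stereocentre), and hypochlorite released in the chlorite stage may attack the alkyne. The fallback replaces chemoselective oxidation by protecting-group differentiation. It sets out from 10:
- TBSCl/imidazole silylates the primary hydroxyl only, giving (2Z,3R)-2-(1-bromoprop-2-yn-1-ylidene)-1-[(tert-butyldimethylsilyl)oxy]hexan-3-ol F4.
- Ac2O/pyridine/DMAP gives (2Z,3R)-2-(1-bromoprop-2-yn-1-ylidene)-1-[(tert-butyldimethylsilyl)oxy]hexan-3-yl acetate F5.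
- HF·pyridine in THF frees the primary alcohol as (2Z,3R)-2-(1-bromoprop-2-yn-1-ylidene)-1-hydroxyhexan-3-yl acetate F6.
- Dess–Martin periodinane gives (2E)-2-[(1R)-1-acetoxybutyl]-3-bromopent-2-en-4-ynal F7.
- Pinnick oxidation comes back at 14, so step 7 is not needed.

**Further compounds**
F1 | step 4 | (3Z,5R)-3-bromo-4-ethenyl-1-(trimethylsilyl)oct-3-en-1-yn-5-ol | CCC[C@@H](O)/C(C=C)=C(\Br)C#C[Si](C)(C)C
F2 | step 4 | (3Z,5R)-3-bromo-4-ethenyloct-3-en-1-yn-5-ol | CCC[C@@H](O)/C(C=C)=C(\Br)C#C
F3 | step 8 | (1R)-1-[(5E)-4-bromo-5-[(chloromercurio)methylidene]-2-oxo-2,5-dihydrofuran-3-yl]butyl acetate | CCC[C@@H](OC(C)=O)C1=C(Br)/C(=C\[Hg]Cl)OC1=O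
F4 | step 6 | (2Z,3R)-2-(1-bromoprop-2-yn-1-ylidene)-1-[(tert-butyldimethylsilyl)oxy]hexan-3-ol | CCC[C@@H](O)/C(CO[Si](C)(C)C(C)(C)C)=C(\Br)C#C
F5 | step 6 | (2Z,3R)-2-(1-bromoprop-2-yn-1-ylidene)-1-[(tert-butyldimethylsilyl)oxy]hexan-3-yl acetate | CCC[C@@H](OC(C)=O)/C(CO[Si](C)(C)C(C)(C)C)=C(\Br)C#C
F6 | step 6 | (2Z,3R)-2-(1-bromoprop-2-yn-1-ylidene)-1-hydroxyhexan-3-yl acetate | CCC[C@@H](OC(C)=O)/C(CO)=C(\Br)C#C
F7 | step 6 | (2E)-2-[(1R)-1-acetoxybutyl]-3-bromopent-2-en-4-ynal | CCC[C@@H](OC(C)=O)/C(C=O)=C(\Br)C#C
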